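**Retrosynthetic overview**
1. Target 17 ⇐ tri-O-methyl bis-isoflavone 16 by one global BBr3 demethylation at the end; methyl is the ether that survives KOH, Tl(III) and HCl.
2. Both chromen-4-one rings of 16 are closed last and together from bis-chalcone 13: 2'-O-acetylation, double Tl(III) oxidative 1,2-aryl shift, acid cyclisation.
3. 13 ⇐ chalcone-aldehyde 8 + acetophenone 11 by a Claisen–Schmidt aldol that joins the two halves; 8 ⇐ keto-acetal 4 + anisaldehyde 5 by a first Claisen–Schmidt aldol.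
4. The diaryl ether is made first: SNAr of 2',3'-dihydroxy-4'-methoxyacetophenone 1 on 4-fluorobenzaldehyde 2, then the aldehyde is masked as a dioxolane.
5. 11 ⇐ 2-chlororesorcinol 9 by Nencki C-acetylation and selective 4-O-methylation.

Assumption: the target has no stereocentre and no configurationally stable axis, so there is no enantiomer to control; the only stereo-elements in the route are transient (E-enones, and sp3 carbons that later become sp2).

**Step 1**
Reactants: 1 2',3'-dihydroxy-4'-methoxyacetophenone; 2 4-fluorobenzaldehyde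
Product: 3 4-(3-acetyl-2-hydroxy-6-methoxyphenoxy)benzaldehyde
Conditions: K2CO3 (2.2 equiv), 2 (1.05 equiv), dry DMF, 90 °C, Ar, 14 h; dil. HCl work-up
Reagents that add atoms: none
Why: SNAr (addition–elimination) on the para-formyl-activated aryl fluoride, in which the 3-OH reacts because the 2-OH is locked in a hydrogen bond to the acetyl C=O (the same selectivity as in K2CO3 alkylations of 2,3-dihydroxyacetophenones), and carbonate is too weak a base to start ketone–aldehyde aldol chemistry.

**Step 2**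
Reactants: 3 4-(3-acetyl-2-hydroxy-6-methoxyphenoxy)benzaldehyde
Product: 4 1-{3-[4-(1,3-dioxolan-2-yl)phenoxy]-2-hydroxy-4-methoxyphenyl}ethan-1-one
Conditions: HOCH2CH2OH (1.5 equiv), p-TsOH (2 mol%), toluene, Dean–Stark reflux
Reagents that add atoms: ethylene glycol, OCCO
Why: Chemoselective acetalisation, since the aryl aldehyde reacts far faster than the chelated, donor-conjugated aryl methyl ketone, which leaves the ketone as the only enolisable carbonyl for the next step.

**Step 3**
Reactants: 4 1-{3-[4-(1,3-dioxolan-2-yl)phenoxy]-2-hydroxy-4-methoxyphenyl}ethan-1-one; 5 4-methoxybenzaldehyde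
Product: 7 (E)-1-{3-[4-(1,3-dioxolan-2-yl)phenoxy]-2-hydroxy-4-methoxyphenyl}-3-(4-methoxyphenyl)prop-2-en-1-one, via racemic β-hydroxy ketone 6 (not isolated)
Conditions: 5 (1.3 equiv), KOH (50% aq, 10 equiv), EtOH, rt, 48 h; then cold dil. AcOH to pH 6
Reagents that add atoms: none
Why: Claisen–Schmidt crossed aldol condensation in which 4 is the only enolisable partner and 5 the only free aldehyde (the dioxolane is base-stable); E1cB dehydration of 6 removes its carbinol stereocentre and gives the thermodynamic E-enone.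

**Step 4**
Reactants: 7 (E)-chalcone dioxolane
Product: 8 4-{2-hydroxy-6-methoxy-3-[(E)-3-(4-methoxyphenyl)prop-2-enoyl]phenoxy}benzaldehyde
Conditions: 1 M HCl, THF, rt, 2 h
Reagents that add atoms: water, O
Why: Acid-catalysed acetal hydrolysis under conditions too mild (rt, dilute acid) to cyclise the 2'-hydroxychalcone to a flavanone or isomerise the enone.

**Step 5**
Reactants: 9 2-chlororesorcinol (2-chlorobenzene-1,3-diol)
Product: 10 1-(3-chloro-2,4-dihydroxyphenyl)ethan-1-one
Conditions: glacial AcOH, anhydrous ZnCl2 (1.5 equiv), 140 °C, 1 h; then dil. HCl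
Reagents that add atoms: acetic acid, CC(=O)O
Why: Nencki reaction (ZnCl2-promoted Friedel–Crafts C-acylation of a resorcinol), which on the C2-symmetric substrate can only give the 4-acyl product (ortho to one OH, para to the other), and the first acyl group deactivates the ring against a second.

**Step 6**
Reactants: 10 1-(3-chloro-2,4-dihydroxyphenyl)ethan-1-one
Product: 11 1-(3-chloro-2-hydroxy-4-methoxyphenyl)ethan-1-one
Conditions: MeI (1.1 equiv), K2CO3 (1.1 equiv), acetone, reflux, 6 h
Reagents that add atoms: iodomethane, CI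
Why: Williamson etherification selective for the 4-OH, because the 2-OH is chelated to the ketone and much less nucleophilic (the resacetophenone → paeonol selectivity).

**Step 7**
Reactants: 8 chalcone-aldehyde; 11 1-(3-chloro-2-hydroxy-4-methoxyphenyl)ethan-1-one
Product: 13 (E)-1-(3-chloro-2-hydroxy-4-methoxyphenyl)-3-(4-{2-hydroxy-6-methoxy-3-[(E)-3-(4-methoxyphenyl)prop-2-enoyl]phenoxy}phenyl)prop-2-en-1-one, via racemic β-hydroxy ketone 12 (not isolated)
Conditions: 11 (1.1 equiv), KOH (50% aq, 12 equiv), EtOH–THF, rt, 48 h; then cold 1 M HCl to pH 3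
Reagents that add atoms: none
Why: Claisen–Schmidt crossed aldol condensation that joins the two halves, in which 11 is the only enolisable ketone, the aldehyde of 8 is the most electrophilic site (the existing enone has no α-H and is deactivated as its 2'-phenoxide towards Michael addition), and E1cB dehydration of 12 gives the E-enone.

**Step 8**
Reactants: 13 bis-chalcone
Product: 14 2-chloro-6-[(E)-3-(4-{2-acetoxy-6-methoxy-3-[(E)-3-(4-methoxyphenyl)prop-2-enoyl]phenoxy}phenyl)prop-2-enoyl]-3-methoxyphenyl acetate (13 with both 2'-OH groups acetylated)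
Conditions: Ac2O (6 equiv), pyridine, DMAP (10 mol%), rt → 40 °C, 12 h
Reagents that add atoms: acetic anhydride, CC(=O)OC(C)=O
Why: DMAP-catalysed O-acylation of both chelated phenols, which blocks the 2'-OH participation that diverts Tl(III) oxidations of 2'-hydroxychalcones to aurones when the migrating ring is only moderately electron-rich (the 4-aryloxyphenyl ring here).

**Step 9**
Reactants: 14 bis-chalcone diacetate
Product: 15 2-chloro-6-[2-(4-{2-acetoxy-3-[3,3-dimethoxy-2-(4-methoxyphenyl)propanoyl]-6-methoxyphenoxy}phenyl)-3,3-dimethoxypropanoyl]-3-methoxyphenyl acetate (mixture of diastereomers)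
Conditions: Tl(NO3)3·3H2O (2.4 equiv), MeOH–CH2Cl2 (3:1), rt, 16 h; filter off TlNO3, NaHCO3 wash
Reagents that add atoms: methanol, CO
Why: Thallium(III) nitrate oxidative rearrangement of chalcones (oxythallation, then 1,2-shift of the electron-rich 4-alkoxy- or 4-aryloxy-phenyl ring with loss of Tl(I), then trapping of the oxocarbenium ion by MeOH) at both enones, where the two new α-stereocentres form without control and are destroyed in step 10.

**Step 10**
Reactants: 15 bis(dimethyl acetal) diacetate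
Product: 16 8-chloro-7-methoxy-3-(4-{[7-methoxy-3-(4-methoxyphenyl)-4-oxo-4H-chromen-8-yl]oxy}phenyl)-4H-chromen-4-one
Conditions: HCl (1.25 M in MeOH), reflux, 4 h
Reagents that add atoms: none
Why: Acid methanolysis of both aryl acetates followed by cyclocondensation of each freed phenol onto its β-keto acetal with loss of methanol closes both chromen-4-one rings (the classical end of the chalcone → isoflavone sequence) and makes both α-carbons sp2.

**Step 11**
Reactants: 16 tri-O-methyl bis-isoflavone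
Product: 17 bisoflavolin J, 8-chloro-7-hydroxy-3-(4-{[7-hydroxy-3-(4-hydroxyphenyl)-4-oxo-4H-chromen-8-yl]oxy}phenyl)-4H-chromen-4-one
Conditions: BBr3 (1 M in CH2Cl2, 10 equiv), CH2Cl2, −78 °C → rt, 16 h; then ice-water
Reagents that add atoms: none
Why: Lewis-acid cleavage of the three aryl methyl ethers (O-boronium formation, SN2 attack of bromide on methyl), which leaves the diaryl ether, the aryl chloride and the chromenones untouched.

**Compound list**
1 | 2',3'-dihydroxy-4'-methoxyacetophenone, 1-(2,3-dihydroxy-4-methoxyphenyl)ethan-1-one | CC(=O)c1ccc(OC)c(O)c1O | starting material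
2 | 4-fluorobenzaldehyde | O=Cc1ccc(F)cc1 | starting material
3 | 4-(3-acetyl-2-hydroxy-6-methoxyphenoxy)benzaldehyde | CC(=O)c1ccc(OC)c(Oc2ccc(C=O)cc2)c1O | intermediate
4 | 1-{3-[4-(1,3-dioxolan-2-yl)phenoxy]-2-hydroxy-4-methoxyphenyl}ethan-1-one | CC(=O)c1ccc(OC)c(Oc2ccc(C3OCCO3)cc2)c1O | intermediate
5 | 4-methoxybenzaldehyde | COc1ccc(C=O)cc1 | starting material
6 | 1-{3-[4-(1,3-dioxolan-2-yl)phenoxy]-2-hydroxy-4-methoxyphenyl}-3-hydroxy-3-(4-methoxyphenyl)propan-1-one, racemic aldol adduct, not isolated | COc1ccc(C(O)CC(=O)c2ccc(OC)c(Oc3ccc(C4OCCO4)cc3)c2O)cc1 | intermediate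
7 | (E)-1-{3-[4-(1,3-dioxolan-2-yl)phenoxy]-2-hydroxy-4-methoxyphenyl}-3-(4-methoxyphenyl)prop-2-en-1-one | COc1ccc(/C=C/C(=O)c2ccc(OC)c(Oc3ccc(C4OCCO4)cc3)c2O)cc1 | intermediate
8 | 4-{2-hydroxy-6-methoxy-3-[(E)-3-(4-methoxyphenyl)prop-2-enoyl]phenoxy}benzaldehyde | COc1ccc(/C=C/C(=O)c2ccc(OC)c(Oc3ccc(C=O)cc3)c2O)cc1 | intermediate
9 | 2-chlororesorcinol, 2-chlorobenzene-1,3-diol | Oc1cccc(O)c1Cl | starting material
10 | 1-(3-chloro-2,4-dihydroxyphenyl)ethan-1-one | CC(=O)c1ccc(O)c(Cl)c1O | intermediate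
11 | 1-(3-chloro-2-hydroxy-4-methoxyphenyl)ethan-1-one | CC(=O)c1ccc(OC)c(Cl)c1O | intermediate
12 | 1-(3-chloro-2-hydroxy-4-methoxyphenyl)-3-hydroxy-3-(4-{2-hydroxy-6-methoxy-3-[(E)-3-(4-methoxyphenyl)prop-2-enoyl]phenoxy}phenyl)propan-1-one, racemic aldol adduct, not isolated | COc1ccc(/C=C/C(=O)c2ccc(OC)c(Oc3ccc(C(O)CC(=O)c4ccc(OC)c(Cl)c4O)cc3)c2O)cc1 | intermediate
13 | (E)-1-(3-chloro-2-hydroxy-4-methoxyphenyl)-3-(4-{2-hydroxy-6-methoxy-3-[(E)-3-(4-methoxyphenyl)prop-2-enoyl]phenoxy}phenyl)prop-2-en-1-one (bis-chalcone) | COc1ccc(/C=C/C(=O)c2ccc(OC)c(Oc3ccc(/C=C/C(=O)c4ccc(OC)c(Cl)c4O)cc3)c2O)cc1 | intermediate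
14 | 2-chloro-6-[(E)-3-(4-{2-acetoxy-6-methoxy-3-[(E)-3-(4-methoxyphenyl)prop-2-enoyl]phenoxy}phenyl)prop-2-enoyl]-3-methoxyphenyl acetate (bis-chalcone diacetate) | COc1ccc(/C=C/C(=O)c2ccc(OC)c(Oc3ccc(/C=C/C(=O)c4ccc(OC)c(Cl)c4OC(C)=O)cc3)c2OC(C)=O)cc1 | intermediate
15 | 2-chloro-6-[2-(4-{2-acetoxy-3-[3,3-dimethoxy-2-(4-methoxyphenyl)propanoyl]-6-methoxyphenoxy}phenyl)-3,3-dimethoxypropanoyl]-3-methoxyphenyl acetate, mixture of diastereomers | COc1ccc(C(C(OC)OC)C(=O)c2ccc(OC)c(Oc3ccc(C(C(OC)OC)C(=O)c4ccc(OC)c(Cl)c4OC(C)=O)cc3)c2OC(C)=O)cc1 | intermediate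
16 | 8-chloro-7-methoxy-3-(4-{[7-methoxy-3-(4-methoxyphenyl)-4-oxo-4H-chromen-8-yl]oxy}phenyl)-4H-chromen-4-one | COc1ccc(-c2coc3c(Oc4ccc(-c5coc6c(Cl)c(OC)ccc6c5=O)cc4)c(OC)ccc3c2=O)cc1 | intermediate
17 | bisoflavolin J, 8-chloro-7-hydroxy-3-(4-{[7-hydroxy-3-(4-hydroxyphenyl)-4-oxo-4H-chromen-8-yl]oxy}phenyl)-4H-chromen-4-one | O=c1c(-c2ccc(Oc3c(O)ccc4c(=O)c(-c5ccc(O)cc5)coc34)cc2)coc2c(Cl)c(O)ccc12 | target

**Totals**
Total step count: 11.
Longest linear sequence: 9 steps (steps 1, 2, 3, 4, 7, 8, 9, 10, 11; the branch 9 → 10 → 11 adds steps 5 and 6).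

**Three steps most likely to fail**

Step 9 (double Tl(III) rearrangement). Both enones must rearrange in one molecule, and the 4-aryloxyphenyl ring migrates less readily than a 4-methoxyphenyl ring. The fallback sets out from 13 and comes back at 16. Bis-chalcone 13 is cyclised by intramolecular oxa-Michael addition (NaOAc, EtOH, reflux) to the bis-flavanone 8-chloro-7-methoxy-2-(4-{[7-methoxy-2-(4-methoxyphenyl)-4-oxochroman-8-yl]oxy}phenyl)chroman-4-one F1 (diastereomer mixture). F1 is then oxidised with [hydroxy(tosyloxy)iodo]benzene (2.4 equiv) in MeCN at reflux. Iodination at C-3, 2 → 3 aryl shift and loss of iodobenzene and a proton give the isoflavone rings of 16 directly, with no acetal stage and no thallium. The phenolic oxygen is already in the ring, so the aurone pathway cannot operate.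

Step 1 (SNAr on the dihydroxyacetophenone). The risks are O-2 arylation or diarylation and some base-induced self-condensation. The fallback sets out from 2 and comes back at 3. Aldehyde 2 is coupled with commercial 2,6-dimethoxyphenol (K2CO3, DMF, 120 °C), which has only one OH, to give 4-(2,6-dimethoxyphenoxy)benzaldehyde F2. Friedel–Crafts acetylation (AcCl, AlCl3 2.5 equiv, CH2Cl2, 0 °C) goes para to one OMe and ortho to the other on the electron-rich ring, giving 4-(3-acetyl-2,6-dimethoxyphenoxy)benzaldehyde F3. BCl3 (CH2Cl2, −78 → 0 °C) then cleaves only the methoxy group chelated to the acetyl carbonyl and gives 3.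

Step 7 (second Claisen–Schmidt in the presence of a chalcone). The risks are Michael addition of the enolate to the existing enone, retro-aldol scrambling and poor solubility in aqueous base. The fallback sets out from 11 and comes back at 13, and it forms the enone under neutral conditions by a Wittig reaction. Ketone 11 is brominated at the side chain with CuBr2 (EtOAc–CHCl3, reflux) to 2-bromo-1-(3-chloro-2-hydroxy-4-methoxyphenyl)ethan-1-one F4. PPh3 (MeCN, rt) gives [2-(3-chloro-2-hydroxy-4-methoxyphenyl)-2-oxoethyl]triphenylphosphonium bromide F5. Aqueous Na2CO3 gives the stabilised ylide 1-(3-chloro-2-hydroxy-4-methoxyphenyl)-2-(triphenyl-λ5-phosphanylidene)ethan-1-one F6. Heating F6 with aldehyde 8 in toluene at reflux gives the E-enone 13.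

**Further compounds**
F1 | step 9 | 8-chloro-7-methoxy-2-(4-{[7-methoxy-2-(4-methoxyphenyl)-4-oxochroman-8-yl]oxy}phenyl)chroman-4-one, mixture of diastereomers | COc1ccc(C2CC(=O)c3ccc(OC)c(Oc4ccc(C5CC(=O)c6ccc(OC)c(Cl)c6O5)cc4)c3O2)cc1
F2 | step 1 | 4-(2,6-dimethoxyphenoxy)benzaldehyde | COc1cccc(OC)c1Oc1ccc(C=O)cc1
F3 | step 1 | 4-(3-acetyl-2,6-dimethoxyphenoxy)benzaldehyde | CC(=O)c1ccc(OC)c(Oc2ccc(C=O)cc2)c1OC
F4 | step 7 | 2-bromo-1-(3-chloro-2-hydroxy-4-methoxyphenyl)ethan-1-one | O=C(CBr)c1ccc(OC)c(Cl)c1O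
F5 | step 7 | [2-(3-chloro-2-hydroxy-4-methoxyphenyl)-2-oxoethyl]triphenylphosphonium bromide | [Br-].O=C(C[P+](c1ccccc1)(c1ccccc1)c1ccccc1)c1ccc(OC)c(Cl)c1O
F6 | step 7 | 1-(3-chloro-2-hydroxy-4-methoxyphenyl)-2-(triphenyl-λ5-phosphanylidene)ethan-1-one | O=C(C=P(c1ccccc1)(c1ccccc1)c1ccccc1)c1ccc(OC)c(Cl)c1O
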